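Start from the even split: if X divides equally between J and an unseen partner, Tuesday's J line holds 0.0100 M, and the G left after one equivalent, 10.0 mM, matches it. That matched case is my zero: [J] and [G] fall in step, and 1/[J] climbs on a straight line.

| flask | X | G | temperature | remark | time |
|---|---|---|---|---|---|
| red | 20 mM | 30 mM | 10 °C | run made earlier |  |
| green | 20 mM | 15 mM | 25 °C | run made earlier |  |
| teal | 20 mM | 22 mM | 10 °C | run made earlier |  |
| Tuesday's | 20 mM | 30.0 mM | 25 °C | everything together at the start | 80 min |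
| Saturday's | 20 mM (fed, over 30 min) | 30.0 mM | 25 °C | all else is in the flask from the start; the feed brings no volume worth counting | 80 min |
| Wednesday's | 20 mM | 30.0 mM (fed, over 30 min) |  | the addition at −5 °C, then warmed to 25 °C; the feed brings no volume worth counting | 80 min |
| Monday's | 20 mM (in portions, 3, over 30 min) | 30.0 mM | 25 °C | first portion at the start, last at 30 min | 80 min |

| run | time / min | J / % | L / % |
|---|---|---|---|
| red | 5.00 | 15.5 | 1.8 |
| red | 15.0 | 22.9 | 7.8 |
| red | 30.0 | 23.0 | 14.6 |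
| red | 40.0 | 22.0 | 17.8 |
| red | 60.0 | 19.2 | 22.2 |
| red | 80.0 | 16.1 | 26.5 |
| red | 120 | 12.2 | 30.9 |
| green | 5.00 | 15.8 | 2.0 |
| green | 8.00 | 19.1 | 4.2 |
| green | 12.0 | 21.1 | 4.4 |
| green | 20.0 | 20.7 | 6.7 |
| green | 30.0 | 22.1 | 7.0 |
| green | 40.0 | 21.1 | 8.1 |
| green | 60.0 | 20.7 | 7.4 |
| teal | 10.0 | 18.7 | 3.2 |
| teal | 15.0 | 20.5 | 4.2 |
| teal | 25.0 | 23.0 | 7.7 |
| teal | 40.0 | 24.3 | 10.5 |
| teal | 60.0 | 23.5 | 13.1 |
| teal | 80.0 | 22.6 | 15.6 |
| teal | 120 | 21.4 | 16.6 |

(standard deviation of a reading: 0.5 percentage points)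



* the best flask by share of J in J plus L; "all alike" if 1.5 percentage points covers them all (Tuesday's / Saturday's / Wednesday's / Monday's / all alike)
* share of J in J plus L at the end, Tuesday's
* share of J in J plus L at the end, Saturday's
* share of J in J plus L at the end, Wednesday's
* share of J in J plus L at the end, Monday's

Red has Tuesday's charges at 10 °C, so I treat Tuesday's as red with a faster clock, faster by a clock factor f. Red's 1/[J] climbs from 0.311 mM⁻¹ to 0.410 mM⁻¹ between 80.0 min and 120 min, a slope of 0.00248 mM⁻¹ min⁻¹ as read.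

Two numbers enter the share. J+L may lie anywhere from red's last 43.1% up to half the charge, which moves the share by 13.8% of itself. The clock factor weighs more: 2 gives 22.8%, 3 gives 16.4%.

So f must be known well. Green's J+L per mM of G at its first reading, over red's, reads 2.06. That makes the tail constant, the climb of 1/[J] at 25 °C, 0.00511 mM⁻¹ min⁻¹.

For Tuesday's I get J at 9.60% and a share of 22.3%. X arrives 15.0 min late on average in Saturday's and Monday's, which gives both 26.1%. I count Wednesday's cold 30 min as lost, which gives 31.6%.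

The forecast also names Wednesday's, with 10.5%, 12.5%, 17% and 11.5% for Tuesday's, Saturday's, Wednesday's and Monday's, saying “Delay helps slightly”, and my Tuesday's figure stands above its.

The flasks give 17.8%, 20.3%, 25.1% and 20.0% in that order, and Wednesday's is best.

    X + G → J + E (k = 264 L mol⁻¹ h⁻¹, Ea = 43.0 kJ mol⁻¹)
    X + G → Q + E (k = 303 L mol⁻¹ h⁻¹, Ea = 39.0 kJ mol⁻¹)
    G + J → L + E (k = 265 L mol⁻¹ h⁻¹, Ea = 48.0 kJ mol⁻¹)
    G + Q → L + E (k = 3.64 L mol⁻¹ h⁻¹, Ea = 60.0 kJ mol⁻¹)
    X + J → D (k = 16.1 L mol⁻¹ h⁻¹, Ea = 74.0 kJ mol⁻¹)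
    (constants at 25 °C)

My shares stand above these, yet Tuesday's J ends at 8.30% against my 9.60%. Now take 0.00511 mM⁻¹ min⁻¹ to the neighbouring flask, Tuesday's with 8.0 mM of X, which has 3.75 equiv of G. It ends with [G] at 18.0 mM. Taking J there as a pseudo-first-order species at that [G], I reckon a half-life of 7.56 min from my tail constant and 8.74 min from the scheme's constant for G + J, so 10.6 or 9.15 such half-lives fit into 80 min. In that flask J ends at 0.0969%, a share of 0.191%.

The numbers in the tables are calculated from invented constants; the scatter is artificial.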